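- About 6810 is what the dawn plateau reads for target made per catalyst charged, and I carry this count, the turnover number, through these flasks.

| setting | dawn | summer | Friday's | Tuesday's | Wednesday's |
|---|---|---|---|---|---|
| starting material | 0.050 M | 0.050 M | 0.050 M | 0.050 M | 0.050 M |
| second substrate | 2 equiv | 2 equiv | 2.00 equiv | 2.00 equiv | 2.00 equiv |
| precatalyst | 0.014 mol% | 0.022 mol% | 0.01 mol% | 0.01 mol% | 0.01 mol% |
| temperature | 30 °C | 52 °C | 20 °C | 40 °C | 60 °C |
| remark | run made earlier | run made earlier |  |  |  |
| time |  |  | 5.0 min | 5.0 min | 5.0 min |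

dawn run (percent of the starting material charged)

| time / min | first complex / % | loaded enzyme / % | target / % | second complex / % | starting material / % |
|---|---|---|---|---|---|
| 0.333 | 0 | 0 | 90.7 | 0 | 7.3 |
| 0.667 | 0.9 | 0 | 94.9 | 0 | 5.5 |
| 1.00 | 0.1 | 0.9 | 96.0 | 0 | 5.0 |
| 1.50 | 0 | 0 | 96.3 | 0.5 | 7.8 |
| 2.00 | 0.8 | 0 | 95.6 | 0 | 5.6 |
| 2.50 | 0 | 0 | 93.6 | 0.6 | 5.7 |

summer run (percent of the starting material charged)

| time / s | first complex / % | loaded enzyme / % | target / % | second complex / % | starting material / % |
|---|---|---|---|---|---|
| 10.0 | 1.3 | 0.9 | 63.4 | 0.4 | 35.5 |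
| 12.0 | 0 | 0.4 | 64.0 | 0.3 | 35.0 |
| 20.0 | 0 | 0 | 66.2 | 1.1 | 35.9 |
| 30.0 | 0 | 0 | 61.8 | 0 | 37.1 |
| 40.0 | 1.2 | 1.2 | 62.5 | 1.2 | 35.9 |
| 50.0 | 0.1 | 0.9 | 63.5 | 0 | 37.6 |

(standard deviation of a reading: 1 percentage point)

- which of these there is most of at the end, counted by the starting material in it, Friday's (starting material / second complex / first complex / loaded enzyme / target)
- which of these there is most of at the end, counted by the starting material in it, Tuesday's (starting material / second complex / first complex / loaded enzyme / target)
- which of these there is most of at the end, counted by the starting material in it, Wednesday's (starting material / second complex / first complex / loaded enzyme / target)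
- the largest of these amounts at the end, in percent of the starting material charged, Friday's
- the largest of these amounts at the end, in percent of the starting material charged, Tuesday's
- the largest of these amounts at the end, in percent of the starting material charged, Wednesday's

- the numbers in the tables scatter with a standard deviation of 1 percentage point

- In the first instants the fresh catalyst works fast: dawn's target reads 90.7% at 0.333 min, and summer's reads 63.4% at 10.0 s.
- The complexes read zero within the scatter of 1 point, and the catalyst charged is 0.014 mol% at dawn and 0.022 mol% in summer, on the starting material.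
- In the middle, dawn's target climbs to 96.0% at 1.00 min, while summer's is already flat, between 61.8% and 66.2% up to 50.0 s.
- At the end, starting material, the limiting reagent if one of each is used, still reads 5.7% at dawn and 37.6% in summer, with second substrate charged at 2 equiv.
- These plateaus could be equilibrium or dead catalyst, and the readings can't separate the two, so I bet on dead catalyst and freeze the count at each temperature.
- Summer's count reads 2890, lower than dawn's, so the count halves every 17.8 K if it falls exponentially with temperature.
- My carried quantity is the turnover number at 40 °C, target per catalyst charged, 4610.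
- At 0.01 mol% that gives Tuesday's 46.1% target by my reckoning, leaving starting material ahead at 53.9%.
- The same rule gives Wednesday's 21.2% target and lets Friday's reach about 100%.
- The forecast “read the plateaus as equilibrium” and differs from me: target at 98% on Friday's, target at 85% on Tuesday's, and starting material at 54% on Wednesday's.
- The flasks give target at 97.0% on Friday's, target at 55.5% on Tuesday's, and starting material at 73.9% on Wednesday's.

    starting material + free enzyme ⇌ first complex (K = 45.0 M⁻¹, k = 1.20 × 10⁶ M⁻¹ s⁻¹, Ea = 16.0 kJ mol⁻¹, ΔH = 11.0 kJ mol⁻¹)
    precatalyst → free enzyme (k = 0.830 s⁻¹, Ea = 81.0 kJ mol⁻¹)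
    second substrate + loaded enzyme ⇌ second complex (K = 27.0 M⁻¹, k = 6.20 × 10⁵ M⁻¹ s⁻¹, Ea = 16.0 kJ mol⁻¹, ΔH = 11.0 kJ mol⁻¹)
    second complex → free enzyme + target (k = 3200 s⁻¹, Ea = 51.0 kJ mol⁻¹)
    first complex → spent catalyst (k = 0.250 s⁻¹, Ea = 79.0 kJ mol⁻¹)
    first complex ⇌ loaded enzyme + first product (K = 0.0630 M, k = 3000 s⁻¹, Ea = 61.0 kJ mol⁻¹, ΔH = −33.0 kJ mol⁻¹)
    free enzyme → unfolded enzyme (k = 4.20 × 10⁻⁴ s⁻¹, Ea = 193 kJ mol⁻¹)
    (constants at 20 °C)

- On Friday's, first complex has a half-life of 2.8 s towards spent catalyst by that step alone, against 28 min for free enzyme towards unfolded enzyme by that step alone. Tuesday's ends with 97.8% of its catalyst spent and 2.23% unfolded, and its count of 5550 is above my 4610, with starting material still 44.5% at 50.0 min. Tuesday's flask with 5.00 equiv of second substrate counts 6450, with 97.5% of its catalyst spent.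

All runs stem from a simulated flask for an exercise.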